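**Retrosynthetic overview**
- Feature: the cis-fused junction C3a(OH)/C8a(CH3) with oxygen at C5 (path C3a–C4–C5) is an aldol array. Without C6 and its methyl group, the seven-membered ring shrinks to six and the bicycle is the (3aR,7aR) Hajos–Parrish ketol skeleton.
- Late stage: the C5–O ester bond comes from acylation of the secondary allylic alcohol. The C5 carbinol comes from the C5 enone by reduction directed by the C3a hydroxyl. C6=C7 comes from dehydrogenation of the 6-methyl ketone.
- Key disconnection: C5–C6 and C6–C7. In the forward sense diazoethane inserts CH(CH3) into the C5–CH2 bond of a cis-hydrindan-5-one.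
- Hydrindanone: the C3–isopropyl bond is made by conjugate addition to the C1 enone of the C5-ketalised ketol, and the C1 oxygen is then removed through the enol triflate.
- Ring order: the five-membered ring is bought, the six-membered ring is closed by the D-proline aldol, and it is then enlarged to the seven-membered ring.

Key step: step 14

Remark: hydrindanes keep the numbering of ketol 4 throughout (C1 next to C7a, C3 next to C3a, C5 the six-ring carbonyl carbon), hydroazulenes use C3 (iPr), C3a (O), C5, C6, C7, C8, C8a (CH3), and C6 of 19 is expected as an epimer mixture, of which one epimer (6S) is drawn because C6 becomes sp2 in step 15.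

Step 1
Reactants: 1 2-methylcyclopentane-1,3-dione; 2 methyl vinyl ketone
Product: 3 2-methyl-2-(3-oxobutyl)cyclopentane-1,3-dione
Conditions: H2O, AcOH (cat.), 70 °C
Reagents that add atoms: none
Why: Michael addition of the acidic 1,3-dione to the enone in water should stop at the mono-adduct because C2 has no acidic hydrogen left afterwards, and no stereocentre is formed.

Step 2
Reactants: 3 2-methyl-2-(3-oxobutyl)cyclopentane-1,3-dione
Product: 4 (3aR,7aR)-3a-hydroxy-7a-methylhexahydro-1H-indene-1,5(4H)-dione (enantiomer of the L-proline-derived Hajos–Parrish ketol; OH and CH3 cis)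
Conditions: D-proline (3 mol %), DMF, 16–20 °C, Ar; crystallisation
Reagents that add atoms: none
Why: In this proline-catalysed aldol desymmetrisation (Hajos–Parrish–Eder–Sauer–Wiechert reaction) the enamine of the side-chain methyl ketone attacks one of the two enantiotopic ring carbonyls through a transition state bridged by the carboxylic acid, so the D-catalyst sets C3a and C7a as R,R, the short tether enforces the cis fusion, and the neutral medium at room temperature leaves the ketol undehydrated.

Step 3
Reactants: 4 ketol
Product: 5 (3aR,7aR)-7a-methyl-3a-(trimethylsilyloxy)hexahydro-1H-indene-1,5(4H)-dione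
Conditions: Me3SiOTf, 2,6-lutidine, CH2Cl2, −78 °C
Reagents that add atoms: trimethylsilyl trifluoromethanesulfonate, C[Si](C)(C)OS(=O)(=O)C(F)(F)F
Why: O-Silylation of the tertiary aldol carbinol with a silyl triflate and a hindered pyridine base should outrun enol silylation of the ketones at −78 °C, and capping the O–H closes the dehydration and retro-aldol channels for the acidic and basic steps that follow.

Step 4
Reactants: 5 silylated ketol
Product: 6 (3aR,7aR)-5,5-ethylenedioxy-7a-methyl-3a-(trimethylsilyloxy)octahydro-1H-inden-1-one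
Conditions: (Me3SiOCH2)2, Me3SiOTf (5 mol %), CH2Cl2, −78 °C; pyridine quench
Reagents that add atoms: 1,2-bis(trimethylsilyloxy)ethane, C[Si](C)(C)OCCO[Si](C)(C)C
Why: Noyori ketalisation is aprotic, water-free and cold, so it avoids the protic acid and heat that dehydrate this aldol, and it should take the unhindered cyclohexanone C5 while the cyclopentanone C1 next to quaternary C7a stays free.

Step 5
Reactants: 6 keto ketal
Product: 8 (3aS,7aR)-5,5-ethylenedioxy-7a-methyl-3a-(trimethylsilyloxy)-3a,4,5,6,7,7a-hexahydro-1H-inden-1-one (C2=C3 enone), via C1 trimethylsilyl enol ether 7 (not isolated)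
Conditions: LiN(iPr)2, THF, −78 °C, then Me3SiCl; solvent exchange; Pd(OAc)2 (1.05 equiv), MeCN, rt
Reagents that add atoms: chlorotrimethylsilane, C[Si](C)(C)Cl (silyl group present in 7 only)
Why: In this Ito–Saegusa oxidation C1 can enolise only toward C2 because C7a is quaternary, divalent palladium binds C2 and β-hydride elimination of H3 gives the enone, and the C3a silyloxy group sits γ to the carbonyl and so cannot leave by E1cB.

Step 6
Reactants: 8 silyloxy enone
Product: 9 (3aS,7aR)-5,5-ethylenedioxy-3a-hydroxy-7a-methyl-3a,4,5,6,7,7a-hexahydro-1H-inden-1-one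
Conditions: Bu4NF, AcOH (1:1), THF, 0 °C
Reagents that add atoms: none
Why: Buffered fluoride cleavage of the Si–O bond builds up no free alkoxide, is not acidic enough to touch the dioxolane, and removes the silyl cap that would otherwise shield the face of C3 that must be attacked next.

Step 7
Reactants: 9 γ-hydroxy enone; 10 isopropylmagnesium chloride
Product: 11 (3R,3aS,7aR)-5,5-ethylenedioxy-3a-hydroxy-3-isopropyl-7a-methyloctahydro-1H-inden-1-one (iPr, OH and CH3 all on one face)
Conditions: 10 (3.5 equiv), CuBr·SMe2 (0.2 equiv), THF, −78 → −40 °C; aq. NH4Cl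
Reagents that add atoms: none
Why: In this copper-catalysed conjugate addition of a Grignard reagent the first equivalent makes the magnesium alkoxide (too poor a leaving group for reductive γ-elimination and an anchor for the magnesium cuprate), 1,2-attack is blocked at neopentyl C1, and the isopropyl group should enter C3 on the convex face that carries O3a and the C7a methyl because the other face is closed by C4H2 and the dioxolane oxygen folded under the five-membered ring, which sets C3 as R.

Step 8
Reactants: 11 hydroxy ketone
Product: 12 (3R,3aS,7aR)-5,5-ethylenedioxy-3-isopropyl-7a-methyl-3a-(trimethylsilyloxy)octahydro-1H-inden-1-one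
Conditions: Me3SiOTf, 2,6-lutidine, CH2Cl2, −78 → −20 °C
Reagents that add atoms: trimethylsilyl trifluoromethanesulfonate, C[Si](C)(C)OS(=O)(=O)C(F)(F)F
Why: This is the same silyl triflate O-silylation as in step 3, and the small Me3Si group is chosen because the carbinol now lies between quaternary C7a and the cis isopropyl group, where a larger group would hardly go on and Me3Si should be unusually robust, while the low temperature spares the dioxolane.

Step 9
Reactants: 12 silyloxy ketone
Product: 13 (3S,3aS,7aR)-5,5-ethylenedioxy-3-isopropyl-7a-methyl-3a-(trimethylsilyloxy)-3a,4,5,6,7,7a-hexahydro-3H-inden-1-yl trifluoromethanesulfonate (C1=C2; spatial arrangement as in 12)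
Conditions: KN(SiMe3)2, THF, −78 °C; PhNTf2, −78 → 0 °C
Reagents that add atoms: N-phenylbis(trifluoromethanesulfonimide), O=S(=O)(N(c1ccccc1)S(=O)(=O)C(F)(F)F)C(F)(F)F
Why: Enolate O-sulfonylation can give only one enol triflate because C1 has α-hydrogens at C2 alone, as in the familiar triflation of neopentyl five-ring ketones of the steroid D-ring type.

Step 10
Reactants: 13 enol triflate
Product: 14 (3S,3aS,7aS)-5,5-ethylenedioxy-3-isopropyl-7a-methyl-3a-(trimethylsilyloxy)-3a,4,5,6,7,7a-hexahydro-3H-indene (C1=C2 alkene; spatial arrangement as in 12)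
Conditions: Pd(OAc)2 (5 mol %), PPh3 (10 mol %), HCO2H, Et3N, DMF, 60 °C
Reagents that add atoms: none
Why: Palladium-catalysed transfer hydrogenolysis of a vinyl triflate with formate (oxidative addition to zerovalent palladium, decarboxylation to a palladium hydride, reductive elimination) removes the C1 oxygen under buffered conditions that ketal and silyl ether should tolerate.

Step 11
Reactants: 14 alkene
Product: 15 (3R,3aS,7aR)-5,5-ethylenedioxy-3-isopropyl-7a-methyl-3a-(trimethylsilyloxy)octahydro-1H-indene
Conditions: H2 (1 atm), PtO2 (5 mol %), EtOAc, rt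
Reagents that add atoms: none
Why: Catalytic hydrogenation of the cis-disubstituted cyclopentene creates no stereocentre, and platinum in a neutral solvent is preferred to palladium because it hardly migrates double bonds, so C3 should not be scrambled through a C2=C3 isomer.

Step 12
Reactants: 15 ketal
Product: 16 (3R,3aS,7aR)-3-isopropyl-7a-methyl-3a-(trimethylsilyloxy)octahydro-5H-inden-5-one
Conditions: PPTS (0.2 equiv), acetone–H2O (9:1), 45 °C
Reagents that add atoms: water, O
Why: In this mild acid-catalysed ketal hydrolysis the exposed dioxolane should react faster than the trimethylsilyl ether buried between C7a and the isopropyl-bearing C3, and the buffered acid is too weak to cause β-elimination.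

Step 13
Reactants: 17 N-ethyl-N-nitrosourea
Product: 18 diazoethane (toluene solution)
Conditions: 40% aq. KOH, toluene, 0 °C; organic layer decanted, dried over KOH pellets, used at once (shield, smooth glassware)
Reagents that add atoms: none
Why: Base-induced cleavage of an N-alkyl-N-nitrosourea is the standard entry to simple diazoalkanes, and drying over KOH keeps water away from the Lewis acid of the next step.

Step 14
Reactants: 16 silylated cis-hydrindan-5-one; 18 diazoethane
Product: 19 (3R,3aS,8aR)-3-isopropyl-6,8a-dimethyl-3a-(trimethylsilyloxy)octahydroazulen-5(1H)-one (C6 epimers; 6S drawn)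
Conditions: Sc(OTf)3 (0.2 equiv, dried), 18 (about 2 equiv, slow addition), toluene–CH2Cl2, −78 → −30 °C
Reagents that add atoms: none
Why: Sc(OTf)3 binds the C5 carbonyl oxygen, the nucleophilic carbon of 18 adds to C5 to give a scandium-bound β-diazonium alkoxide, and the ring bond antiperiplanar to the C–N2 bond shifts to the former diazo carbon as N2 leaves, so C5–C6 forms in the addition and C6–C7 in the 1,2-shift. The closest known reaction type is the Lewis-acid-catalysed homologation of cycloalkanones with non-stabilised diazoalkanes (Büchner–Curtius–Schlotterbeck reaction, a Tiffeneau–Demjanov-type rearrangement). The seven-membered ring arises by ring enlargement and not by cyclisation: one carbon is inserted into the C5–CH2 bond of the six-membered ring while the five-membered ring and the cis fusion are spectators. C3, C3a and C8a are untouched, and the new C6 centre is uncontrolled and enolisable but needs no control because it becomes sp2 in step 15. The step needs migration of the distal CH2 (future C7) and not of C4, which the substrate favours in two ways: C4 is neopentyl, so the rotamer placing C4–C5 anti to N2 pushes the methyl group of the diazo carbon against the C3a substituents, and the β-silyloxy group withdraws electron density from C4 and lowers its migratory aptitude. The silyl cap also shuts off retro-aldol cleavage and O-ethylation, and the α-branched cycloheptanone is less electrophilic than 16, so a second insertion should lag behind.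

Step 15
Reactants: 19 6-methyl hydroazulen-5-one
Product: 21 (3R,3aS,8aR)-3-isopropyl-6,8a-dimethyl-3a-(trimethylsilyloxy)-2,3,3a,4,8,8a-hexahydroazulen-5(1H)-one (C6=C7 enone), via C5=C6 trimethylsilyl enol ether 20 (not isolated)
Conditions: Me3SiI, (Me3Si)2NH, CH2Cl2, −20 °C → rt; filtration, solvent exchange; Pd(OAc)2 (1.1 equiv), MeCN, 40 °C
Reagents that add atoms: iodotrimethylsilane, C[Si](C)(C)I (silyl group present in 20 only)
Why: Equilibrating enol silylation should favour the tetrasubstituted C5=C6 enol silane over the one toward neopentyl C4, and Ito–Saegusa oxidation then gives the conjugated C6=C7 enone, the only ring enone possible because C3a carries no hydrogen.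

Step 16
Reactants: 21 silyloxy enone
Product: 22 (3R,3aS,8aR)-3a-hydroxy-3-isopropyl-6,8a-dimethyl-2,3,3a,4,8,8a-hexahydroazulen-5(1H)-one
Conditions: HF·pyridine, pyridine, THF, 0 °C
Reagents that add atoms: none
Why: Fluoride-driven desilylation in a weakly acidic, base-free medium frees the carbinol without exposing the β-hydroxy enone to alkoxide (retro-aldol) or to strong acid (dehydration).

Step 17
Reactants: 22 β-hydroxy enone
Product: 23 (3R,3aS,5R,8aR)-3-isopropyl-6,8a-dimethyl-2,3,4,5,8,8a-hexahydroazulene-3a,5(1H)-diol (C5–OH trans to C3a–OH on the seven-membered ring)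
Conditions: Me4NBH(OAc)3 (5 equiv), MeCN–AcOH (1:1), −30 °C; aq. potassium sodium tartrate
Reagents that add atoms: none
Why: In the Evans–Saksena reduction the C3a hydroxyl exchanges an acetate on boron and the bound hydride reaches C5 through a six-membered transition state from the face of the C3a oxygen, so the new C5–OH ends up anti (5R), while the reagent is too mild for undirected or 1,4-reduction.

Step 18
Reactants: 23 diol; 24 3,4-dimethoxybenzoyl chloride
Product: 25 (3R,3aS,5R,8aR)-3a-hydroxy-3-isopropyl-6,8a-dimethyl-1,2,3,3a,4,5,8,8a-octahydroazulen-5-yl 3,4-dimethoxybenzoate (target)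
Conditions: 24 (1.2 equiv), Et3N, DMAP (0.1 equiv), CH2Cl2, 0 °C → rt
Reagents that add atoms: none
Why: DMAP-catalysed acylation should take the secondary allylic C5–OH with retention at C5, while the tertiary C3a–OH between C8a and the isopropyl group is too hindered to react.

**Compound list**
1 | 2-methylcyclopentane-1,3-dione | CC1C(=O)CCC1=O | starting material
2 | methyl vinyl ketone | CC(=O)C=C | starting material
3 | 2-methyl-2-(3-oxobutyl)cyclopentane-1,3-dione | CC(=O)CCC1(C)C(=O)CCC1=O | intermediate
4 | (3aR,7aR)-3a-hydroxy-7a-methylhexahydro-1H-indene-1,5(4H)-dione | O=C1C[C@]2(O)CCC(=O)[C@]2(C)CC1 | intermediate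
5 | (3aR,7aR)-7a-methyl-3a-(trimethylsilyloxy)hexahydro-1H-indene-1,5(4H)-dione | O=C1C[C@]2(O[Si](C)(C)C)CCC(=O)[C@]2(C)CC1 | intermediate
6 | (3aR,7aR)-5,5-ethylenedioxy-7a-methyl-3a-(trimethylsilyloxy)octahydro-1H-inden-1-one | O1CCOC13C[C@]2(O[Si](C)(C)C)CCC(=O)[C@]2(C)CC3 | intermediate
7 | C1 trimethylsilyl enol ether of 6 (C1=C2; 3aR,7aR) | O1CCOC13C[C@]2(O[Si](C)(C)C)CC=C(O[Si](C)(C)C)[C@]2(C)CC3 | intermediate
8 | (3aS,7aR)-5,5-ethylenedioxy-7a-methyl-3a-(trimethylsilyloxy)-3a,4,5,6,7,7a-hexahydro-1H-inden-1-one | O1CCOC13C[C@]2(O[Si](C)(C)C)C=CC(=O)[C@]2(C)CC3 | intermediate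
9 | (3aS,7aR)-5,5-ethylenedioxy-3a-hydroxy-7a-methyl-3a,4,5,6,7,7a-hexahydro-1H-inden-1-one | O1CCOC13C[C@]2(O)C=CC(=O)[C@]2(C)CC3 | intermediate
10 | isopropylmagnesium chloride | CC(C)[Mg]Cl | starting material
11 | (3R,3aS,7aR)-5,5-ethylenedioxy-3a-hydroxy-3-isopropyl-7a-methyloctahydro-1H-inden-1-one | O1CCOC13C[C@]2(O)[C@@H](C(C)C)CC(=O)[C@]2(C)CC3 | intermediate
12 | (3R,3aS,7aR)-5,5-ethylenedioxy-3-isopropyl-7a-methyl-3a-(trimethylsilyloxy)octahydro-1H-inden-1-one | O1CCOC13C[C@]2(O[Si](C)(C)C)[C@@H](C(C)C)CC(=O)[C@]2(C)CC3 | intermediate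
13 | (3S,3aS,7aR)-5,5-ethylenedioxy-3-isopropyl-7a-methyl-3a-(trimethylsilyloxy)-3a,4,5,6,7,7a-hexahydro-3H-inden-1-yl trifluoromethanesulfonate | O1CCOC13C[C@]2(O[Si](C)(C)C)[C@@H](C(C)C)C=C(OS(=O)(=O)C(F)(F)F)[C@]2(C)CC3 | intermediate
14 | (3S,3aS,7aS)-5,5-ethylenedioxy-3-isopropyl-7a-methyl-3a-(trimethylsilyloxy)-3a,4,5,6,7,7a-hexahydro-3H-indene | O1CCOC13C[C@]2(O[Si](C)(C)C)[C@@H](C(C)C)C=C[C@]2(C)CC3 | intermediate
15 | (3R,3aS,7aR)-5,5-ethylenedioxy-3-isopropyl-7a-methyl-3a-(trimethylsilyloxy)octahydro-1H-indene | O1CCOC13C[C@]2(O[Si](C)(C)C)[C@@H](C(C)C)CC[C@]2(C)CC3 | intermediate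
16 | (3R,3aS,7aR)-3-isopropyl-7a-methyl-3a-(trimethylsilyloxy)octahydro-5H-inden-5-one | O=C1C[C@]2(O[Si](C)(C)C)[C@@H](C(C)C)CC[C@]2(C)CC1 | intermediate
17 | N-ethyl-N-nitrosourea | CCN(N=O)C(N)=O | starting material
18 | diazoethane | CC=[N+]=[N-] | intermediate
19 | (3R,3aS,8aR)-3-isopropyl-6,8a-dimethyl-3a-(trimethylsilyloxy)octahydroazulen-5(1H)-one (C6 epimers, 6S drawn) | O=C1C[C@]2(O[Si](C)(C)C)[C@@H](C(C)C)CC[C@]2(C)CC[C@@H]1C | intermediate
20 | C5=C6 trimethylsilyl enol ether of 19 (3R,3aS,8aR) | CC1=C(O[Si](C)(C)C)C[C@]2(O[Si](C)(C)C)[C@@H](C(C)C)CC[C@]2(C)CC1 | intermediate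
21 | (3R,3aS,8aR)-3-isopropyl-6,8a-dimethyl-3a-(trimethylsilyloxy)-2,3,3a,4,8,8a-hexahydroazulen-5(1H)-one | O=C1C[C@]2(O[Si](C)(C)C)[C@@H](C(C)C)CC[C@]2(C)CC=C1C | intermediate
22 | (3R,3aS,8aR)-3a-hydroxy-3-isopropyl-6,8a-dimethyl-2,3,3a,4,8,8a-hexahydroazulen-5(1H)-one | O=C1C[C@]2(O)[C@@H](C(C)C)CC[C@]2(C)CC=C1C | intermediate
23 | (3R,3aS,5R,8aR)-3-isopropyl-6,8a-dimethyl-2,3,4,5,8,8a-hexahydroazulene-3a,5(1H)-diol | O[C@@H]1C[C@]2(O)[C@@H](C(C)C)CC[C@]2(C)CC=C1C | intermediate
24 | 3,4-dimethoxybenzoyl chloride | COc1ccc(C(=O)Cl)cc1OC | starting material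
25 | (3R,3aS,5R,8aR)-3a-hydroxy-3-isopropyl-6,8a-dimethyl-1,2,3,3a,4,5,8,8a-octahydroazulen-5-yl 3,4-dimethoxybenzoate | COc1ccc(C(=O)O[C@@H]2C[C@]3(O)[C@@H](C(C)C)CC[C@]3(C)CC=C2C)cc1OC | target

**Total step count:** 18
**Longest linear sequence:** 17 steps (steps 1–12 and 14–18). Step 13 is a one-step side branch.

**Steps most likely to fail**

Step 14. Several processes may interfere:
- competing migration of C4;
- collapse of the diazonium alkoxide by O-alkylation (epoxide formation);
- repeated insertion;
- Lewis-acid-induced loss of the silyloxy group.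

The fallback replaces the diazo insertion by cyclopropanation and oxidative ring opening, and it sets out from 16. Kinetic deprotonation with LiN(iPr)2 in the presence of Me3SiCl (THF, −78 °C) should take the unhindered C6 proton and give the C5=C6 enol silane F1. Ethylidene transfer with Et2Zn/CH3CHI2 (CH2Cl2, 0 °C) should give the methyl-substituted siloxycyclopropane F2. FeCl3 in DMF at 0 °C cleaves the internal cyclopropane bond (Ito–Saegusa ring enlargement) to the β-chloro ketone F3. NaOAc in MeOH then removes HCl. The sequence comes back to the route at 21 and so also spares step 15.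

Step 7. Three processes may interfere:
- poor facial selectivity, that is attack anti to the oxygen from the concave face;
- slow addition next to the fully substituted C3a;
- reduction by β-hydride transfer from the secondary Grignard reagent.

The fallback replaces steric control by delivery from the substrate alkoxide, and it sets out from 9. The magnesium alkoxide of 9 is treated without copper with excess isopropenylmagnesium bromide in THF/DMPU (−78 → 0 °C). This is the alkoxide-directed, ligand-assisted conjugate addition known for 4-oxido enones. The alkenyl group is handed over inside the alkoxide-bound magnesium complex, so it must arrive on the oxygen-bearing face, giving the isopropenyl ketone F4. Hydrogenation of the 1,1-disubstituted alkene with RhCl(PPh3)3/H2 in benzene–EtOH, which does not migrate the double bond, comes back to the route at 11.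

Step 15. Three processes may interfere:
- slow palladation and β-hydride elimination at the fully substituted C6;
- elimination toward the methyl group instead of C7;
- palladium-induced β-elimination of the silyloxy group from the minor enol silane.

The fallback replaces the palladium step by chalcogen chemistry, and it sets out from 20. PhSeCl in CH2Cl2 at −78 °C should convert the enol silane under neutral conditions into the 6-phenylselanyl ketone F5. Oxidation with H2O2/pyridine at 0 °C triggers selenoxide syn-elimination. The sequence comes back to the route at 21.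

**Further compounds**
F1 | step 14 | (3R,3aS,7aR)-3-isopropyl-7a-methyl-3a,5-bis(trimethylsilyloxy)-2,3,3a,4,7,7a-hexahydro-1H-indene (C5=C6 enol silane of 16) | C1=C(O[Si](C)(C)C)C[C@]2(O[Si](C)(C)C)[C@@H](C(C)C)CC[C@]2(C)C1
F2 | step 14 | siloxycyclopropane from F1 with a CH(CH3) bridge across C5–C6 (new centres unassigned) | C[Si](C)(C)OC13C[C@]2(O[Si](C)(C)C)[C@@H](C(C)C)CC[C@]2(C)CC1C3C
F3 | step 14 | (3R,3aS,8aR)-7-chloro-3-isopropyl-6,8a-dimethyl-3a-(trimethylsilyloxy)octahydroazulen-5(1H)-one (C6 and C7 unassigned) | O=C1C[C@]2(O[Si](C)(C)C)[C@@H](C(C)C)CC[C@]2(C)CC(Cl)C1C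
F4 | step 7 | (3R,3aS,7aR)-5,5-ethylenedioxy-3a-hydroxy-7a-methyl-3-(prop-1-en-2-yl)octahydro-1H-inden-1-one | O1CCOC13C[C@]2(O)[C@@H](C(C)=C)CC(=O)[C@]2(C)CC3
F5 | step 15 | (3R,3aS,8aR)-3-isopropyl-6,8a-dimethyl-6-(phenylselanyl)-3a-(trimethylsilyloxy)octahydroazulen-5(1H)-one (C6 unassigned) | O=C1C[C@]2(O[Si](C)(C)C)[C@@H](C(C)C)CC[C@]2(C)CCC1(C)[Se]c3ccccc3
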